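Time with reagent is what these set-ups hand out differently, so I count it in one unit.

| flask | starting material | reagent | time | remark |
|---|---|---|---|---|
| Tuesday's | 0.47 M | 0.940 M | 15 h | a closed flask charged with all of it at once and left for 15 h |
| Thursday's | 0.47 M | 0.940 M |  | one stirred flow tank at steady state, fed with the mixture as stated, mean residence time 150 h |
| Friday's | 0.47 M (fed, over 12.0 h) | 0.940 M | 15 h | a stirred flask in which starting material is dosed at a steady rate over 12.0 h without added volume, worked up at 15 h |
| Sunday's | 0.47 M | 0.940 M |  | a single well-mixed tank run continuously and read at steady state, 15 h in it on average |

    reagent + double product ⇌ tris adduct + by-product (K1 = 0.183, k1 = 2.02 × 10⁻⁵ L mol⁻¹ s⁻¹)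
    reagent + single product → double product + by-product (k2 = 5.03 × 10⁻⁵ L mol⁻¹ s⁻¹)
    starting material + reagent → single product + by-product (k3 = 2.34 × 10⁻⁵ L mol⁻¹ s⁻¹)

- the stated concentrations are those of everything mixed, before any reaction; amounts are the same in each set-up
- the feed brings no volume worth counting
- run time (Tuesday's): 15 h

- the set-up with the highest amount of double product at the outlet or at the end, in percent of the starting material put in ("none" if the first two lie within 2 percentage points) (Tuesday's / Thursday's / Friday's / Sunday's / none)
- amount of double product at the outlet or at the end, in percent of the starting material put in, Tuesday's
- amount of double product at the outlet or at the end, in percent of the starting material put in, Thursday's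
- amount of double product at the outlet or at the end, in percent of the starting material put in, Friday's
- amount of double product at the outlet or at the end, in percent of the starting material put in, Sunday's

My unit is the pseudo-first-order life of starting material, one over k3 times c(reagent) as charged: 12.6 h. Because k2 is larger than k3, I let c(reagent) stay at twice c(starting material) as an estimate. In a closed flask the fraction left, s, is then one over one plus the lives spent. In a tank, the fraction gone divided by s squared equals the lives. Single product follows from the ratio k2/k3, 2.15, and I count the rest as double product.

Which constant must be known well? On Tuesday's flask, doubling k3 gives me 35.9%, and doubling k2 gives 41.5%, so in my reckoning for that flask k2 weighs more. I drop k1 and K1, the step that takes double product on to tris adduct.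

With the constants as given, s is 45.7% on Tuesday's, giving 30.7%. On Thursday's, s is 25.1%, giving 64.8%. On Sunday's, s is 58.9%, giving 24.7%. Friday's mean fed portion spends 9.00 h in the flask, so I treat it as a closed flask of that age: s is 58.4%, giving 18.2%. My winner is Thursday's.

The forecast names Thursday's, with 30% (26% to 34%) for Tuesday's, 62% (56% to 67%) for Thursday's, 17% (13% to 21%) for Friday's and 22% (19% to 26%) for Sunday's, holding that “the batch beats the single tank because of its plug-like time exposure”.

The simulation gives Thursday's as best, with 30.0% on Tuesday's, 62.3% on Thursday's, 17.7% on Friday's and 21.8% on Sunday's. Thursday's tank grants 11.9 lives against 1.19 on Sunday's, and c(starting material) there reads 0.112 M, where my s gives 0.118 M. Friday's flask left ten times as long has 11.4 lives of mean age, my rule gives 85.3%, and the run reads 86.6%.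

(Its constants are assumed; the result is computed.)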